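The earlier runs and the new flask were computed from invented constants; scatter was added.

**Quick number.** Colleague, for your number on the south flask I would test your hunch that its late readings already show the end.

the same everywhere: substrate 0.37 M; second nucleophile 0.185 M
- south: first nucleophile 0.407 M; the very flask that is asked about, followed so far
- north-east: first nucleophile 0.81 M; run made earlier
- flask: first nucleophile 0.407 M; time 80 min

| run | time / min | target / % | other capture product / % |
|---|---|---|---|
| south | 1.00 | 12.6 | 11.6 |
| south | 3.00 | 11.5 | 26.3 |
| south | 6.00 | 10.5 | 37.3 |
| south | 8.00 | 10.4 | 41.5 |
| south | 12.0 | 10.1 | 45.3 |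
| south | 15.0 | 8.7 | 47.0 |
| north-east | 4.00 | 29.4 | 26.4 |
| north-east | 10.0 | 25.3 | 39.8 |
| north-east | 20.0 | 22.5 | 47.4 |
| north-east | 30.0 | 22.6 | 49.5 |
| north-east | 40.0 | 23.3 | 49.5 |
| north-east | 60.0 | 22.7 | 48.9 |

(standard deviation of a reading: 0.5 percentage points)

* ratio of target to other capture product at 3.0 s
* ratio of target to other capture product at 2.0 min
* ratio of target to other capture product at 80 min
* which of target and other capture product there is more of at 80 min

- what is said of target includes idle adduct
- the numbers in the tables scatter with a standard deviation of 0.5 percentage points
- steps thought possible: first nucleophile + intermediate <-> target; substrate <-> intermediate; first nucleophile + target <-> idle adduct; second nucleophile + intermediate -> other capture product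

**The ceiling.** Each other capture product uses one second nucleophile, charged at 0.185 M, less than the substrate at 0.37 M. As limiting reagent it allows at most 50.0 % of other capture product; north-east reads 49.5 % at 40.0 min.

**Holding number.** I take what stays uncaptured as shared between substrate and target, leaving the small amount of intermediate out of the count. Over the last 3 readings of each run, south averages 9.73 % target and north-east 22.9 %. Let S be target over substrate, the substrate being what both products leave, and b the free first nucleophile, its charge less 2 per target, taking target as mostly idle adduct. South gives S = 0.213 at b = 0.335 M; north-east gives S = 0.822 at b = 0.641 M. So between these two runs S rises 3.86-fold for a 1.91-fold b, near the square of b, and the holding number H = S/b² reads 1.90 M⁻² and 2.00 M⁻², on average 1.95 M⁻².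

**South's end.** My reckoning for the south flask shares the 50.0 % left over by S = H·b², which gives target 8.98 % and a ratio of 0.180 at 80 min, with other capture product ahead. For the earlier times I give no number from H and hold to south's readings, which show a ratio of 1.09 at 1.00 min and 0.437 at 3.00 min.

**The result.** The forecast, holding that “the target pool is second order and mostly idle adduct”, gave 2, 0.61 and 0.187, with other capture product ahead. The south flask gives 2.84 at 3.0 s, 0.622 at 2.0 min and 0.183 at 80 min, with target 9.15 % and other capture product 50.0 %.

    first nucleophile + intermediate ⇌ target (K = 3.30 M⁻¹, k = 300 M⁻¹ min⁻¹)
    substrate ⇌ intermediate (K = 0.00480, k = 1.20 min⁻¹)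
    first nucleophile + target ⇌ idle adduct, settled at all times (K = 120 M⁻¹)
    second nucleophile + intermediate → other capture product (k = 220 M⁻¹ min⁻¹)

**What stands.** At 80 min in the south flask, second nucleophile stands at 0 %, and the half-life of intermediate by capture is 170 h, far longer than the time asked about. The south flask's substrate 40.7 %, target 9.15 % and first nucleophile 83.6 % of its charge then give H = 1.95 M⁻².

**More substrate.** In the flask with 0.63 M of substrate, the ceiling is 29.4 %, b is 0.284 M with the target share above, and H gives a ratio of 0.326. That flask computes to 0.331, with 60.6 % substrate.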